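**Strategy.** The flavanone unit is disconnected at both bonds that join ring A to ring C: O1–C8a and C4–C4a. These two adjacent ring-A carbons, with the C5 oxygen next to C4a and the C7 oxygen beyond, are the termini of a 3,5-dioxygenated aryne whose triple bond the C5 alkoxy group polarises. The key step is a formal [4+2] annulation: the alkoxide of an (R)-3-aryl-3-hydroxypropanoate, whose aryl group already carries perbenzylated luteolin through the C6'–C8 biaryl bond, adds to 3,5-bis(benzyloxy)benzyne and the aryl anion closes onto the ester. Ring C closes with ring A attached in one operation, C2 is retained, and hydrogenolysis of eight benzyl ethers finishes.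

Key step: step 11

Remark: flavonoid numbering is used (ring C: O1, C2, C3, C4; ring A: C4a, C5–C8, C8a; ring B primed); the tri-ortho-substituted biaryl axis is treated as configurationally unspecified, as in the target, so compounds from 7 onward may appear as interconverting rotamers, which does not affect C2.

Step 1
Reactants: 1 luteolin
Product: 2 5,7,3',4'-tetrakis(benzyloxy)flavone
Conditions: BnBr (excess), K2CO3, DMF, 80 °C
Reagents that add atoms: benzyl bromide BrCc1ccccc1
Why: Williamson etherification of all four phenols, the hydrogen-bonded 5-OH being the slowest and driven to completion by excess bromide and heat.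

Step 2
Reactants: 2 5,7,3',4'-tetrakis(benzyloxy)flavone
Product: 3 8-iodo-5,7,3',4'-tetrakis(benzyloxy)flavone
Conditions: NIS, TFA (cat.), CH2Cl2/MeCN, 0 °C to rt
Reagents that add atoms: N-iodosuccinimide O=C1CCC(=O)N1I
Why: Electrophilic aromatic iodination of the phloroglucinol-type ring A, which in fully O-alkylated 5,7-dioxygenated flavones is expected at C8 and not at C6 or on the carbonyl-deactivated ring B.

Step 3
Reactants: 4 3,4-bis(benzyloxy)benzaldehyde
Product: 5 2-bromo-4,5-bis(benzyloxy)benzaldehyde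
Conditions: Br2, NaOAc, AcOH, rt
Reagents that add atoms: bromine BrBr
Why: Electrophilic aromatic bromination para to the 3-benzyloxy group (the position ortho to the formyl group), as in the bromination of veratraldehyde, with NaOAc buffering the HBr so that the benzyl ethers survive.

Step 4
Reactants: 5 2-bromo-4,5-bis(benzyloxy)benzaldehyde
Product: 6 4,5-bis(benzyloxy)-2-(4,4,5,5-tetramethyl-1,3,2-dioxaborolan-2-yl)benzaldehyde
Conditions: B2pin2, PdCl2(dppf) (cat.), KOAc, 1,4-dioxane, 90 °C
Reagents that add atoms: bis(pinacolato)diboron CC1(C)OB(OC1(C)C)B1OC(C)(C)C(C)(C)O1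
Why: Miyaura borylation of the aryl bromide, in which the weak base KOAc avoids biaryl homocoupling and leaves the aldehyde untouched.

Step 5
Reactants: 3 8-iodo-5,7,3',4'-tetrakis(benzyloxy)flavone; 6 4,5-bis(benzyloxy)-2-(4,4,5,5-tetramethyl-1,3,2-dioxaborolan-2-yl)benzaldehyde
Product: 7 4,5-bis(benzyloxy)-2-[5,7,3',4'-tetrakis(benzyloxy)flavon-8-yl]benzaldehyde
Conditions: Pd(OAc)2 (cat.), SPhos, K3PO4, toluene/H2O, 90 °C
Reagents that add atoms: none
Why: Suzuki–Miyaura coupling that forms the C6'–C8 biaryl bond, the bulky electron-rich biarylphosphine being chosen for the doubly ortho-flanked iodide.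

Step 6
Reactants: 7 4,5-bis(benzyloxy)-2-[5,7,3',4'-tetrakis(benzyloxy)flavon-8-yl]benzaldehyde
Product: 8 ethyl 3-{4,5-bis(benzyloxy)-2-[5,7,3',4'-tetrakis(benzyloxy)flavon-8-yl]phenyl}-3-oxopropanoate
Conditions: N2CHCO2Et, NbCl5 (cat.), CH2Cl2, rt
Reagents that add atoms: ethyl diazoacetate CCOC(=O)C=[N+]=[N-]
Why: Roskamp homologation, in which Lewis-acid-activated addition of the diazo ester to the aldehyde is followed by a 1,2-hydride shift with loss of N2 to give the beta-keto ester directly.

Step 7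
Reactants: 8 ethyl 3-{4,5-bis(benzyloxy)-2-[5,7,3',4'-tetrakis(benzyloxy)flavon-8-yl]phenyl}-3-oxopropanoate
Product: 9 ethyl (3R)-3-{4,5-bis(benzyloxy)-2-[5,7,3',4'-tetrakis(benzyloxy)flavon-8-yl]phenyl}-3-hydroxypropanoate
Conditions: RuCl[(R,R)-TsDPEN](p-cymene) (cat.), HCO2H/Et3N (5:2), DMF, 40 °C
Reagents that add atoms: none
Why: Noyori asymmetric transfer hydrogenation of the aryl ketone, where the (R,R)-ligand should give the (R)-carbinol in the sense established for aryl ketones whose aryl group outranks the alkyl branch, while the flavone vinylogous ester, the ethyl ester and the benzyl ethers are not reduced.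

Step 8
Reactants: 10 3,5-bis(benzyloxy)phenol
Product: 11 3,5-bis(benzyloxy)phenyl N-isopropylcarbamate
Conditions: i-PrNCO, Et3N (cat.), CH2Cl2, rt
Reagents that add atoms: isopropyl isocyanate CC(C)N=C=O
Why: Base-catalysed addition of the phenol to the isocyanate installs a carbamate that serves both as directing group for metalation and as a base-cleavable mask of the phenol.

Step 9
Reactants: 11 3,5-bis(benzyloxy)phenyl N-isopropylcarbamate
Product: 14 3,5-bis(benzyloxy)-2-(trimethylsilyl)phenyl N-isopropylcarbamate, via N-TBS carbamate 12 (not isolated), via N-TBS 2-TMS carbamate 13 (not isolated)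
Conditions: TBSOTf, TMEDA, Et2O, 0 °C to rt; n-BuLi, TMEDA, -78 °C; TMSCl, -78 °C to rt; aq NaHSO4
Reagents that add atoms: chlorotrimethylsilane C[Si](C)(C)Cl
Why: Directed ortho-metalation, in which transient N-silylation removes the acidic N–H, the carbamate and the neighbouring benzyloxy group together direct lithiation to C2 between them, TMSCl traps the aryllithium at -78 °C before any anionic Fries shift, and the N-silyl group is lost on acidic aqueous work-up.

Step 10
Reactants: 14 3,5-bis(benzyloxy)-2-(trimethylsilyl)phenyl N-isopropylcarbamate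
Product: 16 3,5-bis(benzyloxy)-2-(trimethylsilyl)phenyl trifluoromethanesulfonate, via silylphenol 15 (not isolated)
Conditions: DBU, Et2NH, MeCN, 40 °C; then PhNTf2, rt
Reagents that add atoms: N-phenylbis(trifluoromethanesulfonimide) O=S(=O)(N(c1ccccc1)S(=O)(=O)C(F)(F)F)C(F)(F)F
Why: E1cB cleavage of the N-monosubstituted carbamate (the isocyanate is trapped by Et2NH as a urea) followed by in situ triflation of the phenoxide, under non-acidic conditions that avoid protodesilylation of the electron-rich arylsilane.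

Step 11
Reactants: 9 ethyl (3R)-3-{4,5-bis(benzyloxy)-2-[5,7,3',4'-tetrakis(benzyloxy)flavon-8-yl]phenyl}-3-hydroxypropanoate; 16 3,5-bis(benzyloxy)-2-(trimethylsilyl)phenyl trifluoromethanesulfonate
Product: 19 (2R)-5,7-bis(benzyloxy)-2-{4,5-bis(benzyloxy)-2-[5,7,3',4'-tetrakis(benzyloxy)flavon-8-yl]phenyl}chroman-4-one, via TMS ether 17 (not isolated), via aryne 18 (not isolated)
Conditions: (Me3Si)2NH, TMSCl (cat.), THF, rt, then evaporation; then 16 (1.5 equiv), KF, 18-crown-6, THF, 0 °C to rt
Reagents that add atoms: none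
Why: Proposed new method: fluoride unmasks the alkoxide from silyl ether 17 in an aprotic medium while it releases aryne 18 from 16; the alkoxide adds to the aryne carbon distal to the 3-benzyloxy group and the resulting aryl anion attacks the tethered ethyl ester and expels ethoxide, so that O1–C8a and C4–C4a form in one operation. The closest known reaction types are the fluoride-mediated annulation of arynes with salicylate esters to xanthones (heteroatom addition, then acyl capture by the aryl anion) and the Parham cyclisation of ortho-lithiated aryl ethers onto a tethered carboxyl derivative to give chroman-4-ones; an aliphatic secondary alkoxide has not been shown as the nucleophile of such a tandem. Ring C closes in a 6-exo-trig acyl substitution, ring A being delivered intact by the aryne. No stereocentre is formed: C2 is the carbinol carbon of 9, its C–O bond is never broken, and the (R) configuration from step 7 is carried through with retention. The step needs regioselective addition to the unsymmetrical aryne, which the inductive polarisation of the triple bond by the flanking benzyloxy group secures (oxygen to the distal carbon, carbanion next to OBn, hence the 5,7-dioxygenated ring A), and ring closure faster than protonation of the aryl anion, which the absence of any O–H (latent alkoxide) and the six-membered transition state favour. Mild temperature and a short reaction time are chosen to limit retro-aldol cleavage of the alkoxide and base-induced opening of ring C.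

Step 12
Reactants: 19 (2R)-5,7-bis(benzyloxy)-2-{4,5-bis(benzyloxy)-2-[5,7,3',4'-tetrakis(benzyloxy)flavon-8-yl]phenyl}chroman-4-one
Product: 20 (2R)-2-[4,5-dihydroxy-2-(5,7,3',4'-tetrahydroxyflavon-8-yl)phenyl]-5,7-dihydroxychroman-4-one (CNP0228504.1)
Conditions: H2 (1 atm), 10% Pd/C, THF/MeOH, rt
Reagents that add atoms: none
Why: Global hydrogenolysis of the eight aryl benzyl ethers under neutral conditions, which should be much faster than reduction of the flavone C2=C3 bond, the C4 ketone or the benzylic C2–O1 bond and should leave the base-sensitive C2 configuration untouched.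

**Compound list**

1 | luteolin (5,7,3',4'-tetrahydroxyflavone) | O=c1cc(-c2ccc(O)c(O)c2)oc2cc(O)cc(O)c12 | starting material
2 | 5,7,3',4'-tetrakis(benzyloxy)flavone | O=c1cc(-c2ccc(OCc3ccccc3)c(OCc3ccccc3)c2)oc2cc(OCc3ccccc3)cc(OCc3ccccc3)c12 | intermediate
3 | 8-iodo-5,7,3',4'-tetrakis(benzyloxy)flavone | O=c1cc(-c2ccc(OCc3ccccc3)c(OCc3ccccc3)c2)oc2c(I)c(OCc3ccccc3)cc(OCc3ccccc3)c12 | intermediate
4 | 3,4-bis(benzyloxy)benzaldehyde | O=Cc1ccc(OCc2ccccc2)c(OCc2ccccc2)c1 | starting material
5 | 2-bromo-4,5-bis(benzyloxy)benzaldehyde | O=Cc1cc(OCc2ccccc2)c(OCc2ccccc2)cc1Br | intermediate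
6 | 4,5-bis(benzyloxy)-2-(4,4,5,5-tetramethyl-1,3,2-dioxaborolan-2-yl)benzaldehyde | O=Cc1cc(OCc2ccccc2)c(OCc2ccccc2)cc1B1OC(C)(C)C(C)(C)O1 | intermediate
7 | 4,5-bis(benzyloxy)-2-[5,7,3',4'-tetrakis(benzyloxy)flavon-8-yl]benzaldehyde | O=Cc1cc(OCc2ccccc2)c(OCc2ccccc2)cc1-c1c(OCc2ccccc2)cc(OCc2ccccc2)c2c(=O)cc(-c3ccc(OCc4ccccc4)c(OCc4ccccc4)c3)oc12 | intermediate
8 | ethyl 3-{4,5-bis(benzyloxy)-2-[5,7,3',4'-tetrakis(benzyloxy)flavon-8-yl]phenyl}-3-oxopropanoate | CCOC(=O)CC(=O)c1cc(OCc2ccccc2)c(OCc2ccccc2)cc1-c1c(OCc2ccccc2)cc(OCc2ccccc2)c2c(=O)cc(-c3ccc(OCc4ccccc4)c(OCc4ccccc4)c3)oc12 | intermediate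
9 | ethyl (3R)-3-{4,5-bis(benzyloxy)-2-[5,7,3',4'-tetrakis(benzyloxy)flavon-8-yl]phenyl}-3-hydroxypropanoate | CCOC(=O)C[C@@H](O)c1cc(OCc2ccccc2)c(OCc2ccccc2)cc1-c1c(OCc2ccccc2)cc(OCc2ccccc2)c2c(=O)cc(-c3ccc(OCc4ccccc4)c(OCc4ccccc4)c3)oc12 | intermediate
10 | 3,5-bis(benzyloxy)phenol | Oc1cc(OCc2ccccc2)cc(OCc2ccccc2)c1 | starting material
11 | 3,5-bis(benzyloxy)phenyl N-isopropylcarbamate | CC(C)NC(=O)Oc1cc(OCc2ccccc2)cc(OCc2ccccc2)c1 | intermediate
12 | 3,5-bis(benzyloxy)phenyl N-(tert-butyldimethylsilyl)-N-isopropylcarbamate | CC(C)N(C(=O)Oc1cc(OCc2ccccc2)cc(OCc2ccccc2)c1)[Si](C)(C)C(C)(C)C | intermediate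
13 | 3,5-bis(benzyloxy)-2-(trimethylsilyl)phenyl N-(tert-butyldimethylsilyl)-N-isopropylcarbamate | CC(C)N(C(=O)Oc1cc(OCc2ccccc2)cc(OCc2ccccc2)c1[Si](C)(C)C)[Si](C)(C)C(C)(C)C | intermediate
14 | 3,5-bis(benzyloxy)-2-(trimethylsilyl)phenyl N-isopropylcarbamate | CC(C)NC(=O)Oc1cc(OCc2ccccc2)cc(OCc2ccccc2)c1[Si](C)(C)C | intermediate
15 | 3,5-bis(benzyloxy)-2-(trimethylsilyl)phenol | Oc1cc(OCc2ccccc2)cc(OCc2ccccc2)c1[Si](C)(C)C | intermediate
16 | 3,5-bis(benzyloxy)-2-(trimethylsilyl)phenyl trifluoromethanesulfonate | O=S(=O)(Oc1cc(OCc2ccccc2)cc(OCc2ccccc2)c1[Si](C)(C)C)C(F)(F)F | intermediate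
17 | ethyl (3R)-3-{4,5-bis(benzyloxy)-2-[5,7,3',4'-tetrakis(benzyloxy)flavon-8-yl]phenyl}-3-(trimethylsilyloxy)propanoate | CCOC(=O)C[C@@H](O[Si](C)(C)C)c1cc(OCc2ccccc2)c(OCc2ccccc2)cc1-c1c(OCc2ccccc2)cc(OCc2ccccc2)c2c(=O)cc(-c3ccc(OCc4ccccc4)c(OCc4ccccc4)c3)oc12 | intermediate
18 | 3,5-bis(benzyloxy)benzyne (1,2-didehydro-3,5-bis(benzyloxy)benzene) | C1#CC(OCc2ccccc2)=CC(OCc2ccccc2)=C1 | intermediate
19 | (2R)-5,7-bis(benzyloxy)-2-{4,5-bis(benzyloxy)-2-[5,7,3',4'-tetrakis(benzyloxy)flavon-8-yl]phenyl}chroman-4-one | O=C1C[C@H](c2cc(OCc3ccccc3)c(OCc3ccccc3)cc2-c2c(OCc3ccccc3)cc(OCc3ccccc3)c3c(=O)cc(-c4ccc(OCc5ccccc5)c(OCc5ccccc5)c4)oc23)Oc2cc(OCc3ccccc3)cc(OCc3ccccc3)c21 | intermediate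
20 | (2R)-2-[4,5-dihydroxy-2-(5,7,3',4'-tetrahydroxyflavon-8-yl)phenyl]-5,7-dihydroxychroman-4-one (CNP0228504.1) | O=C1C[C@H](c2cc(O)c(O)cc2-c2c(O)cc(O)c3c(=O)cc(-c4ccc(O)c(O)c4)oc23)Oc2cc(O)cc(O)c21 | target

**Total step count:** 12.
**Longest linear sequence:** 7 steps (steps 1, 2, 5, 6, 7, 11, 12 from luteolin 1; the branch from aldehyde 4 through steps 3, 4, 5, 6, 7, 11, 12 is equally long).

**Steps most likely to fail**

Step 11 (Proposed new method). What may go wrong: the aryl anion is protonated, or removes an alpha-hydrogen of the ester with subsequent beta-elimination, faster than it closes ring C. The free alkoxide may also suffer retro-aldol cleavage or elimination, and C2 may lose its configuration by base-induced reversible opening of ring C. The fallback uses known chemistry, sets out from aldehyde 7 and comes back at 19. Claisen–Schmidt condensation of 7 with commercially available 1-[2-hydroxy-4,6-bis(benzyloxy)phenyl]ethanone (CC(=O)c1c(O)cc(OCc2ccccc2)cc1OCc1ccccc1; KOH, EtOH/THF, rt) should give the 2'-hydroxychalcone F1. NaOAc in refluxing EtOH should then close ring C by intramolecular oxa-Michael addition to the racemic octa-O-benzyl flavanone F2. Preparative HPLC on a polysaccharide chiral stationary phase separates the (2R)-enantiomer, which is 19, from the (2S)-enantiomer F3, which is set aside. Steps 6 to 11 are not needed on this path.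

Step 5. What may go wrong: slow transmetalation at the doubly ortho-flanked C8–palladium centre, so that base-induced protodeboronation of the ortho-formyl boronate 6 and hydrodeiodination of 3 take over. The fallback sets out from bromide 5 and comes back at 7 by a base-free Stille coupling. Bromide 5 is stannylated ((Bu3Sn)2, Pd(PPh3)4, toluene, 110 °C) to 4,5-bis(benzyloxy)-2-(tributylstannyl)benzaldehyde F4, which is coupled with iodide 3 (Pd(PPh3)4, CuI, DMF, 80 °C) to give 7. Step 4 then falls away.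

Step 6. What may go wrong: aryl migration competing with the hydride shift in the diazonium betaine of this electron-rich aldehyde, or sluggish addition of the diazo ester to the hindered carbonyl group. The fallback sets out from 7 and comes back at 8. Reformatsky addition (Zn, BrCH2CO2Et, THF, reflux) should give the racemic ethyl 3-aryl-3-hydroxypropanoate F5, and Dess–Martin oxidation (CH2Cl2, rt) should convert it into beta-keto ester 8.

**Further compounds**

F1 | step 11 | (E)-1-[2-hydroxy-4,6-bis(benzyloxy)phenyl]-3-{4,5-bis(benzyloxy)-2-[5,7,3',4'-tetrakis(benzyloxy)flavon-8-yl]phenyl}prop-2-en-1-one | O=C(/C=C/c1cc(OCc2ccccc2)c(OCc2ccccc2)cc1-c1c(OCc2ccccc2)cc(OCc2ccccc2)c2c(=O)cc(-c3ccc(OCc4ccccc4)c(OCc4ccccc4)c3)oc12)c1c(O)cc(OCc2ccccc2)cc1OCc1ccccc1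
F2 | step 11 | racemic 5,7-bis(benzyloxy)-2-{4,5-bis(benzyloxy)-2-[5,7,3',4'-tetrakis(benzyloxy)flavon-8-yl]phenyl}chroman-4-one | O=C1CC(c2cc(OCc3ccccc3)c(OCc3ccccc3)cc2-c2c(OCc3ccccc3)cc(OCc3ccccc3)c3c(=O)cc(-c4ccc(OCc5ccccc5)c(OCc5ccccc5)c4)oc23)Oc2cc(OCc3ccccc3)cc(OCc3ccccc3)c21
F3 | step 11 | (2S)-5,7-bis(benzyloxy)-2-{4,5-bis(benzyloxy)-2-[5,7,3',4'-tetrakis(benzyloxy)flavon-8-yl]phenyl}chroman-4-one | O=C1C[C@@H](c2cc(OCc3ccccc3)c(OCc3ccccc3)cc2-c2c(OCc3ccccc3)cc(OCc3ccccc3)c3c(=O)cc(-c4ccc(OCc5ccccc5)c(OCc5ccccc5)c4)oc23)Oc2cc(OCc3ccccc3)cc(OCc3ccccc3)c21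
F4 | step 5 | 4,5-bis(benzyloxy)-2-(tributylstannyl)benzaldehyde | CCCC[Sn](CCCC)(CCCC)c1cc(OCc2ccccc2)c(OCc2ccccc2)cc1C=O
F5 | step 6 | racemic ethyl 3-{4,5-bis(benzyloxy)-2-[5,7,3',4'-tetrakis(benzyloxy)flavon-8-yl]phenyl}-3-hydroxypropanoate | CCOC(=O)CC(O)c1cc(OCc2ccccc2)c(OCc2ccccc2)cc1-c1c(OCc2ccccc2)cc(OCc2ccccc2)c2c(=O)cc(-c3ccc(OCc4ccccc4)c(OCc4ccccc4)c3)oc12
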